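**Retrosynthetic overview**
1. Torilin comes from the C8-epi alcohol by Mitsunobu angeloylation with inversion. The tertiary C11 acetate comes from an isopropenyl group by HAT hydration and acetylation.
2. The cyclopentenone ring is formed last, by aldol condensation of a 1,4-diketone. The diketone comes from carbonyl-assisted alkyne hydration. C1 is set by enolate alkylation anti to the C10 methyl.
3. The seven-membered ring is formed by RCM of a vinyl ketone and an allylic silyl ether. C7 is set by anti-selective cuprate addition to the γ-silyloxy enone.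
4. C8 is set by a ketoreductase (KRED) reduction of a vinyl ketone. C10 comes from organocatalytic desymmetrisation of 3-methylglutaric anhydride.
5. Ring order: a temporary δ-lactone, then the cycloheptenone (RCM), then the cyclopentenone (aldol).

**Assumptions**
- Small commercial reagents (Grignards, MeNHOMe, TBSCl, etc.) are given by name and SMILES in the reagent line and are not numbered. Angelic acid is numbered because it is the acyl building block.
- The cinchona catalyst pseudo-enantiomer and the KRED are chosen (screened) to give the stated (S) products.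

## Route

**Step 1**
Reactants: 1, 3-methylglutaric anhydride
Product: 2, (3S)-5-methoxy-3-methyl-5-oxopentanoic acid
Conditions: (DHQD)2AQN (10 mol %), MeOH (3 equiv), MTBE, –20 °C, 48 h
Reagents that add atoms: methanol, CO
Why: The cinchona catalyst delivers MeOH to one of the two enantiotopic carbonyls (catalytic asymmetric anhydride desymmetrisation), setting C10 (S) at about 90 % ee, which is upgraded at Step 5.

**Step 2**
Reactants: 2
Product: 3, methyl (3S)-5-[methoxy(methyl)amino]-3-methyl-5-oxopentanoate
Conditions: MeNH(OMe)·HCl, EDC·HCl, Et3N, CH2Cl2, 0 °C → rt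
Reagents that add atoms: N,O-dimethylhydroxylamine, CNOC
Why: Carbodiimide amide coupling acts only on the free acid, so the two chain ends are now differentiated and C10 is untouched.

**Step 3**
Reactants: 3
Product: 4, methyl (3S)-3-methyl-5-oxohept-6-enoate
Conditions: CH2=CHMgBr (1.05 equiv), THF, –40 °C, 1 h
Reagents that add atoms: vinylmagnesium bromide, C=C[Mg]Br
Why: In the Weinreb ketone synthesis the chelated tetrahedral intermediate prevents over-addition and leaves the methyl ester intact.

**Step 4**
Reactants: 4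
Product: 5, methyl (3S,5S)-5-hydroxy-3-methylhept-6-enoate
Conditions: ketoreductase (NADPH-dependent alcohol dehydrogenase, (S)-selective panel enzyme), NADP+, iPrOH (10 % v/v), KPi pH 7.0/DMSO, 30 °C, 24 h
Reagents that add atoms: none (only hydride/H+)
Why: The enzyme delivers hydride to one face of the vinyl ketone and sets C8 (S), overriding the weak 1,3-induction from C10 to give the 3,5-cis series.

**Step 5**
Reactants: 5
Product: 6, (4S,6S)-4-methyl-6-vinyltetrahydro-2H-pyran-2-one
Conditions: PPTS (10 mol %), PhMe, 60 °C, 6 h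
Reagents that add atoms: none (MeOH is lost)
Why: Acid-catalysed intramolecular transesterification gives the cis-δ-lactone. No stereocentre is touched, and chromatography removes any trans lactone derived from the minor enantiomer of 2, upgrading ee.

**Step 6**
Reactants: 6
Product: 7, (3S,5S)-5-hydroxy-N-methoxy-N,3-dimethylhept-6-enamide
Conditions: MeNH(OMe)·HCl, AlMe3, CH2Cl2, 0 °C → rt
Reagents that add atoms: N,O-dimethylhydroxylamine, CNOC
Why: Al-mediated Weinreb aminolysis opens the lactone and reveals the C8 carbinol and the C5-end carbonyl in differentiated form.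

**Step 7**
Reactants: 7
Product: 8, (3S,5S)-5-[(tert-butyldimethylsilyl)oxy]-N-methoxy-N,3-dimethylhept-6-enamide
Conditions: TBSCl, imidazole, DMF, 0 °C → rt
Reagents that add atoms: TBSCl, CC(C)(C)[Si](C)(C)Cl
Why: Silyl protection of the secondary allylic alcohol; C8 is not affected.

**Step 8**
Reactants: 8
Product: 9, (5S,7S)-7-[(tert-butyldimethylsilyl)oxy]-5-methylnona-1,8-dien-3-one
Conditions: CH2=CHMgBr (1.5 equiv), THF, –20 °C → 0 °C
Reagents that add atoms: vinylmagnesium bromide, C=C[Mg]Br
Why: A second Weinreb ketone synthesis gives the RCM precursor without over-addition.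

**Step 9**
Reactants: 9
Product: 10, (4S,6S)-4-(TBSO)-6-methylcyclohept-2-en-1-one
Conditions: Hoveyda–Grubbs II (5 mol %), CH2Cl2 (5 mM), 40 °C, 12 h
Reagents that add atoms: none (ethylene is lost)
Why: Ring-closing metathesis forms the seven-membered enone, and the C8 and C10 substituents favour cyclisation; no new stereocentre is created.

**Step 10**
Reactants: 11's precursor 10
Product: 11, (4S,6S,7R)-7-(but-2-yn-1-yl)-4-(TBSO)-6-methylcyclohept-2-en-1-one
Conditions: LDA, THF, –78 °C; then HMPA, CC#CCBr, –78 → –40 °C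
Reagents that add atoms: 1-bromo-2-butyne, CC#CCBr
Why: The enone has only one enolisable α′-carbon (C1), so the enolate alkylation is regiospecific, and the electrophile enters anti to the adjacent C10 methyl, setting C1 (trans-alkylation).

**Step 11**
Reactants: 11
Product: 12, (2R,3S,5S,6R)-2-(but-2-yn-1-yl)-5-(TBSO)-3-methyl-6-(prop-1-en-2-yl)cycloheptan-1-one
Conditions: CH2=C(Me)MgBr, CuBr·SMe2 (20 mol %), TMSCl, THF, –78 °C; then 1 M HCl/THF, 0 °C, 5 min
Reagents that add atoms: isopropenylmagnesium bromide, CC(=C)[Mg]Br (TMSCl is removed in the work-up)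
Why: Cu-catalysed 1,4-addition to the γ-silyloxy enone occurs anti to the C8 OTBS, setting C7 so that the isopropenyl group lies on the same face as the C10 methyl.

**Step 12**
Reactants: 12
Product: 13, (2R,3S,5S,6S)-2-(but-2-yn-1-yl)-5-(TBSO)-6-(2-hydroxypropan-2-yl)-3-methylcycloheptan-1-one
Conditions: Co(acac)2 (5 mol %), PhSiH3, O2 (1 atm), iPrOH, rt
Reagents that add atoms: oxygen, O=O
Why: Mukaiyama HAT hydration is Markovnikov-selective for the 1,1-disubstituted alkene and tolerates the ketone, internal alkyne and silyl ether; no stereocentre changes.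

**Step 13**
Reactants: 13
Product: 14, (2R,3S,5S,6S)-6-(2-acetoxypropan-2-yl)-2-(but-2-yn-1-yl)-5-(TBSO)-3-methylcycloheptan-1-one
Conditions: Ac2O (10 equiv), DMAP (1 equiv), Et3N, CH2Cl2, 40 °C, 24 h
Reagents that add atoms: acetic anhydride, CC(=O)OC(C)=O
Why: DMAP-catalysed acylation caps the tertiary alcohol as the final C11 acetate before the later acid/base steps.

**Step 14**
Reactants: 14
Product: 15, (2R,3S,5S,6S)-6-(2-acetoxypropan-2-yl)-5-(TBSO)-3-methyl-2-(2-oxobutyl)cycloheptan-1-one
Conditions: Ph3PAuCl (3 mol %), AgOTf (3 mol %), MeOH/H2O 9:1, 60 °C, 6 h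
Reagents that add atoms: water, O
Why: Au(I)-catalysed carbonyl-assisted hydration puts the new ketone at the γ-alkyne carbon (5-exo attack by the C5 carbonyl oxygen), giving the ethyl ketone of the 1,4-diketone.

**Step 15**
Reactants: 15
Product: 16, (1R,7S,8S,10S)-11-acetoxy-8-(TBSO)guai-4-en-3-one
Conditions: pyrrolidine (20 mol %), AcOH (20 mol %), PhMe, 80 °C, 6 h
Reagents that add atoms: none (water is lost)
Why: Intramolecular aldol condensation of the 1,4-diketone (Paal-type cyclopentenone annulation) closes the five-membered ring and gives the conjugated tetrasubstituted C4=C5 enone; the mild amine/acid conditions spare the acetate and C1 stays trans to C10.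

**Step 16**
Reactants: 16
Product: 17, (1R,7S,8S,10S)-11-acetoxy-8-hydroxyguai-4-en-3-one
Conditions: HF·pyridine, pyridine/THF, 0 °C → rt, 6 h
Reagents that add atoms: none
Why: Fluoride-mediated Si–O cleavage under buffered, weakly acidic conditions leaves the enone and the tertiary acetate intact.

**Step 17**
Reactants: 17; 18, angelic acid ((2Z)-2-methylbut-2-enoic acid)
Product: 19, torilin
Conditions: PPh3 (2 equiv), DIAD (2 equiv), 18 (3 equiv), PhMe, 0 °C → rt, 12 h
Reagents that add atoms: none (angelic acid 18 is the numbered acyl donor)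
Why: Mitsunobu esterification proceeds by SN2 with inversion at C8, converting 8S into 8R and placing the Z-angelate cis to the C7 side chain, with the Z-alkene geometry retained at rt.

## Compound list

1 | 3-methylglutaric anhydride | O=C1CC(C)CC(=O)O1 | starting material
2 | (3S)-5-methoxy-3-methyl-5-oxopentanoic acid | OC(=O)C[C@H](C)CC(=O)OC | intermediate
3 | methyl (3S)-5-[methoxy(methyl)amino]-3-methyl-5-oxopentanoate | CON(C)C(=O)C[C@H](C)CC(=O)OC | intermediate
4 | methyl (3S)-3-methyl-5-oxohept-6-enoate | C=CC(=O)C[C@H](C)CC(=O)OC | intermediate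
5 | methyl (3S,5S)-5-hydroxy-3-methylhept-6-enoate | C=C[C@@H](O)C[C@H](C)CC(=O)OC | intermediate
6 | (4S,6S)-4-methyl-6-vinyltetrahydro-2H-pyran-2-one | C=C[C@@H]1C[C@H](C)CC(=O)O1 | intermediate
7 | (3S,5S)-5-hydroxy-N-methoxy-N,3-dimethylhept-6-enamide | C=C[C@@H](O)C[C@H](C)CC(=O)N(C)OC | intermediate
8 | (3S,5S)-5-(TBSO)-N-methoxy-N,3-dimethylhept-6-enamide | C=C[C@@H](O[Si](C)(C)C(C)(C)C)C[C@H](C)CC(=O)N(C)OC | intermediate
9 | (5S,7S)-7-(TBSO)-5-methylnona-1,8-dien-3-one | C=C[C@@H](O[Si](C)(C)C(C)(C)C)C[C@H](C)CC(=O)C=C | intermediate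
10 | (4S,6S)-4-(TBSO)-6-methylcyclohept-2-en-1-one | O=C1C=C[C@@H](O[Si](C)(C)C(C)(C)C)C[C@H](C)C1 | intermediate
11 | (4S,6S,7R)-7-(but-2-yn-1-yl)-4-(TBSO)-6-methylcyclohept-2-en-1-one | O=C1C=C[C@@H](O[Si](C)(C)C(C)(C)C)C[C@H](C)[C@H]1CC#CC | intermediate
12 | (2R,3S,5S,6R)-2-(but-2-yn-1-yl)-5-(TBSO)-3-methyl-6-(prop-1-en-2-yl)cycloheptan-1-one | O=C1C[C@H](C(C)=C)[C@@H](O[Si](C)(C)C(C)(C)C)C[C@H](C)[C@H]1CC#CC | intermediate
13 | (2R,3S,5S,6S)-2-(but-2-yn-1-yl)-5-(TBSO)-6-(2-hydroxypropan-2-yl)-3-methylcycloheptan-1-one | O=C1C[C@H](C(C)(C)O)[C@@H](O[Si](C)(C)C(C)(C)C)C[C@H](C)[C@H]1CC#CC | intermediate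
14 | (2R,3S,5S,6S)-6-(2-acetoxypropan-2-yl)-2-(but-2-yn-1-yl)-5-(TBSO)-3-methylcycloheptan-1-one | O=C1C[C@H](C(C)(C)OC(C)=O)[C@@H](O[Si](C)(C)C(C)(C)C)C[C@H](C)[C@H]1CC#CC | intermediate
15 | (2R,3S,5S,6S)-6-(2-acetoxypropan-2-yl)-5-(TBSO)-3-methyl-2-(2-oxobutyl)cycloheptan-1-one | O=C1C[C@H](C(C)(C)OC(C)=O)[C@@H](O[Si](C)(C)C(C)(C)C)C[C@H](C)[C@H]1CC(=O)CC | intermediate
16 | (1R,7S,8S,10S)-11-acetoxy-8-(TBSO)guai-4-en-3-one | CC(C)(C)[Si](C)(C)O[C@H]1C[C@H](C)[C@H]2CC(=O)C(C)=C2C[C@@H]1C(C)(C)OC(C)=O | intermediate
17 | (1R,7S,8S,10S)-11-acetoxy-8-hydroxyguai-4-en-3-one | O[C@H]1C[C@H](C)[C@H]2CC(=O)C(C)=C2C[C@@H]1C(C)(C)OC(C)=O | intermediate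
18 | angelic acid, (2Z)-2-methylbut-2-enoic acid | C/C=C(/C)C(=O)O | starting material
19 | torilin, (1R,7S,8R,10S)-8-angeloyloxy-11-acetoxyguai-4-en-3-one | C/C=C(/C)C(=O)O[C@@H]1C[C@H](C)[C@H]2CC(=O)C(C)=C2C[C@@H]1C(C)(C)OC(C)=O | target

**Total steps:** 17. **Longest linear sequence:** 17 steps (1 → 19).

**Three steps most likely to fail, with fallbacks**
1. **Step 11 (C7 facial selectivity of the cuprate addition in a flexible seven-membered ring).** Fallback: accept a C7 mixture, then remove TBS, oxidise C8 to the ketone, and equilibrate C7 (α to the C8 ketone). Then reduce with a ketoreductase chosen for the cis-hydroxy product. This sets C7 and C8 by enzyme control and makes the final Mitsunobu inversion unnecessary.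
2. **Step 14 (regioselectivity of the alkyne hydration; loss of TBS or furan formation under Au/Ag acidity).** Fallback: in Step 10 alkylate with 2-bromo-N-methoxy-N-methylacetamide instead of the butynyl bromide. In Step 11 trap the enolate as the TMS enol ether, then convert the Weinreb amide to the ethyl ketone with EtMgBr, so the C5 carbonyl stays masked. Acidic work-up then gives the 1,4-diketone without any alkyne hydration.
3. **Step 17 (Mitsunobu inversion at a hindered secondary alcohol flanked by the bulky C7 side chain; competing elimination).** Fallback: oxidise 17 to the C8 ketone (Dess–Martin periodinane) and reduce it with a ketoreductase or L-Selectride to the C8 alcohol with the required configuration. Then angeloylate by the Yamaguchi mixed-anhydride method (2,4,6-trichlorobenzoyl chloride, Et3N, DMAP) to give torilin with net retention instead of SN2 inversion.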